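**Retrosynthetic overview**

1. Numbering: C1 quaternary fusion carbon, C2/C14 acetoxy carbons, C5=C6 ten-ring alkene, C7 lactone O–CH, C8 tertiary carbinol, C9 ketone, C10 fusion CH, C11=C12 with C20H2OH on C11, C17/C19 lactone CH(CH3)/C=O. The strategy rests on C7, an allylic carbinol carbon, lying next to the fully substituted C8 that carries the C17–C19 branch: C7–C8 is cut as the bond of a [2,3]-Wittig shift of a C7 α-oxyallyl anion onto C8 of an O7–C19H2–C17(CH3)=C8(OR) allyl enol ether.
2. That shift contracts a thirteen-membered C7–O–C19 ether to the ten-membered carbocycle. The ether is closed by Williamson alkylation and carries the enol ether with O8 cis to C19 (C9 trans to C19), the geometry that the open-chain E-to-anti rule requires for the target's C7/C8 relation. The freed isopropenyl group becomes the γ-lactone by hydroboration and oxidative lactonization.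
3. The enol ether comes from a β-keto ester grown on a C9 dimethyl ketal. C9–C10 and C1–C2 are made in one cuprate addition–aldol on (R)-4-silyloxy-2-methylcyclohexenone with a nerol-derived C2–C7 aldehyde; C14 is set by directed anti reduction; C11=C12/C20 comes from the C11 ketone through its enol triflate.
4. Ring order: ring A (six-membered, present from step 1), thirteen-membered ether (step 27), ten-membered carbocycle (step 28), γ-lactone (step 30).

Key step: step 28

Remark: stereocentres left open in a SMILES string (epoxide of 9, C8/C17 of 21, C17 of 22, lactol carbon of 41) are carried as mixtures because they are destroyed or reset later.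

**Route**

Step 1
Reactants: 1 4-methoxy-3-methylphenol
Product: 2 4,4-dimethoxy-3-methylcyclohexa-2,5-dien-1-one
Conditions: PhI(OAc)2, MeOH, 0 °C
Reagents that add atoms: methanol, SMILES CO
Why: Oxidative dearomatization of a 4-methoxyphenol in methanol gives the para-quinone monoketal, placing the masked C14 carbonyl next to the methyl-bearing carbon (future C1).

Step 2
Reactants: 2 4,4-dimethoxy-3-methylcyclohexa-2,5-dien-1-one
Product: 3 4,4-dimethoxy-3-methylcyclohex-2-en-1-one
Conditions: H2 (1 atm), RhCl(PPh3)3 (cat.), toluene, rt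
Reagents that add atoms: none
Why: Homogeneous hydrogenation with RhCl(PPh3)3 should saturate the disubstituted alkene of the cross-conjugated dienone well before the trisubstituted one.

Step 3
Reactants: 3 4,4-dimethoxy-3-methylcyclohex-2-en-1-one
Product: 4 (R)-4,4-dimethoxy-3-methylcyclohex-2-en-1-ol
Conditions: RuCl[(R,R)-TsDPEN](p-cymene) (cat.), i-PrOH, rt
Reagents that add atoms: none
Why: Noyori asymmetric transfer hydrogenation reduces the enone 1,2, the alkene taking the place of the arene in the CH/π-controlled transition state, so the (R,R) ligand should give the R carbinol (future C11, a temporary control centre).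

Step 4
Reactants: 4 (R)-4,4-dimethoxy-3-methylcyclohex-2-en-1-ol
Product: 5 (R)-1-(tert-butyldimethylsilyloxy)-4,4-dimethoxy-3-methylcyclohex-2-ene
Conditions: TBSCl, imidazole, DMF, rt
Reagents that add atoms: tert-butyldimethylsilyl chloride, SMILES CC(C)(C)[Si](C)(C)Cl
Why: Standard silylation; the bulky silyl ether later steers the cuprate to the opposite ring face.

Step 5
Reactants: 5 (R)-1-(tert-butyldimethylsilyloxy)-4,4-dimethoxy-3-methylcyclohex-2-ene
Product: 6 (R)-4-(tert-butyldimethylsilyloxy)-2-methylcyclohex-2-en-1-one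
Conditions: PPTS (cat.), acetone–H2O, rt
Reagents that add atoms: water, SMILES O
Why: Mild hydrolysis of the allylic dimethyl ketal unveils the C14 carbonyl and gives the 2-methyl enone with the C11 silyloxy centre γ to it, the silyl ether being stable to pyridinium tosylate.

Step 6
Reactants: 7 nerol
Product: 8 neryl 4-methoxybenzyl ether
Conditions: NaH, PMBCl, Bu4NI (cat.), THF–DMF, 0 °C to rt
Reagents that add atoms: 4-methoxybenzyl chloride, SMILES COc1ccc(CCl)cc1
Why: Williamson etherification of the primary allylic alcohol; the PMB group survives base, hydride and fluoride and leaves under neutral oxidative conditions at step 24.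

Step 7
Reactants: 8 neryl 4-methoxybenzyl ether
Product: 9 6,7-epoxyneryl 4-methoxybenzyl ether
Conditions: mCPBA (1.0 equiv), NaHCO3, CH2Cl2, −20 °C
Reagents that add atoms: 3-chloroperbenzoic acid, SMILES OOC(=O)c1cccc(Cl)c1
Why: Electrophilic epoxidation picks the remote trisubstituted alkene because the 2,3-alkene is deactivated by the allylic ether oxygen.

Step 8
Reactants: 9 6,7-epoxyneryl 4-methoxybenzyl ether
Product: 11 (Z)-6-(4-methoxybenzyloxy)-4-methylhex-4-enal, via diol 10 (not isolated)
Conditions: HIO4·2H2O, THF–Et2O, 0 °C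
Reagents that add atoms: none
Why: Periodic acid opens the epoxide to the glycol (water at the tertiary carbon) and cleaves it (glycol cleavage), leaving the Z alkene untouched and giving the C2 aldehyde.

Step 9
Reactants: 6 (R)-4-(tert-butyldimethylsilyloxy)-2-methylcyclohex-2-en-1-one, 11 (Z)-6-(4-methoxybenzyloxy)-4-methylhex-4-enal
Product: 13 C1–C2 aldol adduct (β-hydroxy ketone), via lithium enolate 12 (not isolated)
Conditions: [CH2=C(OMe)]2CuLi (from methyl vinyl ether, t-BuLi, CuI), THF, −78 to −40 °C; then 11, −78 °C; aq. NH4Cl/NH3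
Reagents that add atoms: methyl vinyl ether (as its lithium cuprate), SMILES COC=C
Why: Conjugate addition of the α-alkoxyvinyl cuprate occurs anti to the C11 silyloxy group, and the lithium enolate then adds to the aldehyde anti to the new C10 substituent through a Zimmerman–Traxler chair (ring E-enolate, aldehyde chain equatorial), which should set C10, the quaternary C1 and C2 in the relative sense of the target.

Step 10
Reactants: 13 C1–C2 aldol adduct
Product: 14 C2 triethylsilyl ether
Conditions: Et3SiCl, imidazole, DMF, 0 °C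
Reagents that add atoms: chlorotriethylsilane, SMILES CC[Si](CC)(CC)Cl
Why: Silylation stops the C2 hydroxyl from adding to the C9 oxocarbenium ion of the next step and shuts the retro-aldol path.

Step 11
Reactants: 14 C2 triethylsilyl ether
Product: 16 C9 dimethyl ketal with C8 primary alcohol, via methoxy epoxide 15 (not isolated)
Conditions: mCPBA (1.05 equiv), NaHCO3, MeOH–CH2Cl2, −40 °C
Reagents that add atoms: 3-chloroperbenzoic acid, SMILES OOC(=O)c1cccc(Cl)c1; methanol, SMILES CO
Why: The electron-rich 1,1-disubstituted enol ether is epoxidized far faster than the trisubstituted alkene, and methanol opens the alkoxy epoxide at the acetal carbon (enol ether to α-hydroxy ketal), giving the C9 dimethyl ketal and the C8 alcohol.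

Step 12
Reactants: 16 C9 dimethyl ketal with C8 primary alcohol
Product: 17 C2,C8-diol ketone (C11 silyl ether kept)
Conditions: PPTS, MeOH, 0 °C
Reagents that add atoms: none
Why: Acid-catalysed methanolysis removes the triethylsilyl ether selectively; the secondary TBS ether is far slower and the dimethyl ketal can only exchange degenerately in methanol.

Step 13
Reactants: 17 C2,C8-diol ketone
Product: 18 C2,C8,C14-triol
Conditions: Me4NBH(OAc)3, MeCN–AcOH, −30 °C
Reagents that add atoms: none
Why: Evans–Saksena reduction: the C2 alkoxy(acetoxy)borohydride delivers hydride intramolecularly through a chair transition state, giving the 1,3-anti diol and so the C14 hydroxyl cis to the C2 branch on ring A.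

Step 14
Reactants: 18 C2,C8,C14-triol
Product: 19 C2/C14 acetonide with free C8 alcohol
Conditions: 2,2-dimethoxypropane, PPTS (cat.), CH2Cl2, 0 °C to rt
Reagents that add atoms: 2,2-dimethoxypropane, SMILES COC(C)(C)OC
Why: Only the C2/C14 1,3-diol can form a six-membered acetonide, which covers both future acetoxy positions with one base-stable group; the C9 ketal is deactivated towards exchange by its α-oxygenated carbon.

Step 15
Reactants: 19 C2/C14 acetonide with free C8 alcohol
Product: 20 C8 aldehyde
Conditions: Dess–Martin periodinane, NaHCO3, CH2Cl2, 0 °C to rt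
Reagents that add atoms: none
Why: Dess–Martin oxidation of the only free hydroxyl gives the non-enolizable α,α-dimethoxy aldehyde under buffered conditions.

Step 16
Reactants: 20 C8 aldehyde
Product: 21 β-hydroxy ester (C8/C17 epimer mixture)
Conditions: LiN(i-Pr)2, ethyl propionate, THF, −78 °C; then 20; aq. NH4Cl
Reagents that add atoms: ethyl propionate, SMILES CCC(=O)OCC
Why: Aldol addition of the lithium ester enolate to the activated aldehyde forms C8–C17 and brings in C17, its methyl and C19; the two new centres need no control because both become sp2.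

Step 17
Reactants: 21 β-hydroxy ester
Product: 22 β-keto ester
Conditions: Dess–Martin periodinane, NaHCO3, CH2Cl2, rt
Reagents that add atoms: none
Why: Oxidation of the secondary carbinol gives the C8 ketone flanked by the ketal and the ester-bearing C17.

Step 18
Reactants: 22 β-keto ester
Product: 24 MOM enol ether ester (O8 cis to C19), via lithium enolate 23 (not isolated)
Conditions: LiN(SiMe3)2, toluene–THF, −78 °C; MOMCl, −78 to 0 °C
Reagents that add atoms: chloromethyl methyl ether, SMILES COCCl
Why: O-alkylation of the lithium-chelated enolate (enolate oxygen and ester carbonyl bridged by lithium) by the hard electrophile should give the enol ether with O8 cis to C19 and C9 cis to the C17 methyl, the geometry the key step needs.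

Step 19
Reactants: 24 MOM enol ether ester
Product: 25 C11 alcohol
Conditions: Bu4NF, THF, rt
Reagents that add atoms: none
Why: Fluoride removes the secondary TBS ether; the vinylogous carbonate, ketal, acetonide and PMB ether are inert to it.

Step 20
Reactants: 25 C11 alcohol
Product: 26 C11 ketone
Conditions: Dess–Martin periodinane, NaHCO3, CH2Cl2, rt
Reagents that add atoms: none
Why: Buffered Dess–Martin oxidation gives the cyclohexanone without epimerizing C10, whose substituent is already equatorial.

Step 21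
Reactants: 26 C11 ketone
Product: 28 C11 enol triflate (C11=C12), via potassium enolate 27 (not isolated)
Conditions: KN(SiMe3)2, THF, −78 °C; Comins' reagent
Reagents that add atoms: N-(5-chloropyridin-2-yl)bis(trifluoromethanesulfonimide), SMILES FC(F)(F)S(=O)(=O)N(c1ccc(Cl)cn1)S(=O)(=O)C(F)(F)F
Why: Kinetic deprotonation takes the C12 methylene, not the hindered C10 methine, and O-sulfonylation fixes the C11=C12 alkene regioselectively.

Step 22
Reactants: 28 C11 enol triflate
Product: 29 C20 allylic alcohol
Conditions: Bu3SnCH2OH, Pd(PPh3)4 (cat.), LiCl, 1,4-dioxane, 90 °C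
Reagents that add atoms: (tributylstannyl)methanol, SMILES CCCC[Sn](CCCC)(CCCC)CO
Why: Stille coupling of the enol triflate with the hydroxymethyl stannane installs C20 on C11 with the C11=C12 alkene in place.

Step 23
Reactants: 29 C20 allylic alcohol
Product: 30 C20 tert-butyldiphenylsilyl ether
Conditions: TBDPSCl, imidazole, CH2Cl2, rt
Reagents that add atoms: tert-butyl(chloro)diphenylsilane, SMILES CC(C)(C)[Si](Cl)(c1ccccc1)c1ccccc1
Why: Silylation of the primary alcohol with a bulky group that survives DDQ, hydride, butyllithium and the mild acids used later, and that shields the C20 protons.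

Step 24
Reactants: 30 C20 tert-butyldiphenylsilyl ether
Product: 31 C7 allylic alcohol
Conditions: DDQ, CH2Cl2–pH 7 buffer, 0 °C
Reagents that add atoms: none
Why: Oxidative PMB cleavage under buffered conditions frees O7 while ketal, acetonide and enol ether stay intact.

Step 25
Reactants: 31 C7 allylic alcohol
Product: 33 C7 allylic chloride, via mesylate 32 (not isolated)
Conditions: MsCl, 2,4,6-collidine, LiCl, DMF, 0 °C
Reagents that add atoms: lithium chloride, SMILES [Li+].[Cl-]
Why: Mesylation and in situ SN2 displacement by chloride convert the primary allylic alcohol without allylic transposition or loss of the Z geometry.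

Step 26
Reactants: 33 C7 allylic chloride
Product: 34 chloro alcohol (C19 allylic alcohol)
Conditions: i-Bu2AlH, CH2Cl2, −78 °C; aq. potassium sodium tartrate
Reagents that add atoms: none
Why: i-Bu2AlH reduces the vinylogous carbonate ester to the allylic alcohol at low temperature, where the allylic chloride is inert.

Step 27
Reactants: 34 chloro alcohol
Product: 36 thirteen-membered C7–O–C19 ether, via sodium alkoxide 35 (not isolated)
Conditions: NaH, Bu4NI (cat.), THF (0.002 M, slow addition), 0 to 45 °C
Reagents that add atoms: none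
Why: Intramolecular Williamson etherification under high dilution, helped by iodide exchange at C7, closes the thirteen-membered bis-allylic ether by SN2 attack of the C19 alkoxide on the primary allylic carbon.

Step 28
Reactants: 36 thirteen-membered C7–O–C19 ether
Product: 38 ten-membered homoallylic alcohol, via C7-lithiated ether 37 (not isolated)
Conditions: n-BuLi, THF–hexane, −78 to −25 °C; aq. NH4Cl
Reagents that add atoms: none
Why: Proposed new method: n-BuLi should remove a C7 proton, which is allylic to C5=C6 and α to the ether oxygen (C19–H lies next to an electron-rich enol ether and C20–H is shielded by the bulky silyl group), and the α-oxyallyl anion then attacks C8 suprafacially through the five-membered envelope C7–O–C19–C17=C8 while O–C19 breaks, leaving C17/C19 as the isopropenyl group and O7 as a lithium alkoxide. The closest known reaction type is the [2,3]-Wittig ring contraction of thirteen-membered bis-allylic ethers to ten-membered homoallylic alcohols, which has not been shown for a fully substituted, oxygen-bearing terminus. The ten-membered carbocycle closes by transannular C7–C8 bond formation inside the thirteen-membered ring (O, C19 and C17 leave the ring), so the reacting ends are already held together. C7 and C8 are set together: with C6 exo on the envelope, the carbanion substituent ends trans to the terminus substituent that was trans to C19 (C9) and cis to the one that was cis to it (O8), the E-to-anti relation of open-chain [2,3]-Wittig shifts, which is why the enol ether carries O8 cis to C19. Which face of C8 is reached (7S,8S rather than 7R,8R) depends on the planar chirality of the ring-E enol ether, which ring A is expected to bias through its trans C1/C10 junction and the acetonide-locked C2, the bridge passing over the C8 face away from the C1 methyl. The step also needs [2,3] over [1,2] shift and retention of the Z C5=C6 geometry, which low temperature and the configurationally stable, fast-rearranging allyl anion should secure.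

Step 29
Reactants: 38 ten-membered homoallylic alcohol
Product: 40 C7,C19-diol, via alkylborane 39 (not isolated)
Conditions: 9-BBN (excess), THF, 0 to 40 °C; then NaOH, H2O2, 0 °C
Reagents that add atoms: hydrogen peroxide, SMILES OO
Why: 9-BBN adds to the 1,1-disubstituted isopropenyl alkene in preference to the two trisubstituted ring alkenes, and in the conformer with the C8–O bond in the alkene plane it should approach anti to the C9 ketal carbon, which places the C17 methyl cis to O8 as the lactone requires.

Step 30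
Reactants: 40 C7,C19-diol
Product: 42 γ-lactone, via lactol 41 (not isolated)
Conditions: TEMPO (cat.), PhI(OAc)2, NaHCO3, CH2Cl2, rt
Reagents that add atoms: none
Why: The oxoammonium oxidation takes the primary C19 alcohol to the aldehyde, which O7 captures as the lactol and which is oxidized on to the γ-lactone (oxidative lactonization of a 1,4-diol).

Step 31
Reactants: 42 γ-lactone
Product: 43 C2,C14-diol
Conditions: PPTS, MeOH, 40 °C
Reagents that add atoms: none
Why: Acid-catalysed transketalization in methanol removes the acetonide of the anti-1,3-diol, while the dimethyl ketal (degenerate exchange), the MOM ether, the silyl ether and the γ-lactone persist.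

Step 32
Reactants: 43 C2,C14-diol
Product: 44 C2,C14-diacetate
Conditions: Ac2O, DMAP, pyridine, rt
Reagents that add atoms: acetic anhydride, SMILES CC(=O)OC(C)=O
Why: DMAP-catalysed acetylation esterifies the two secondary hydroxyls, the only free ones in the molecule.

Step 33
Reactants: 44 C2,C14-diacetate
Product: 45 C9 ketone with free C8 hydroxyl
Conditions: Me2BBr, CH2Cl2, −78 °C; then aq. NaHCO3
Reagents that add atoms: water, SMILES O
Why: Me2BBr cleaves acetal-type C–O bonds at low temperature, so the tertiary MOM ether and the dimethyl ketal fall together and aqueous work-up gives the C8 hydroxyl and the C9 ketone without touching acetates, lactone, silyl ether or the C11=C12 alkene.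

Step 34
Reactants: 45 C9 ketone with free C8 hydroxyl
Product: 46 CNP0140109.1 (target)
Conditions: HF·pyridine, pyridine, THF, 0 °C to rt
Reagents that add atoms: none
Why: Buffered fluoride removes the silyl ether from O20 under conditions that leave the acetates, the α-ketol and the β,γ-unsaturated ketone untouched.

**Compound list**

1 | 4-methoxy-3-methylphenol | COc1ccc(O)cc1C | starting material
2 | 4,4-dimethoxy-3-methylcyclohexa-2,5-dien-1-one | COC1(OC)C=CC(=O)C=C1C | intermediate
3 | 4,4-dimethoxy-3-methylcyclohex-2-en-1-one | COC1(OC)CCC(=O)C=C1C | intermediate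
4 | (R)-4,4-dimethoxy-3-methylcyclohex-2-en-1-ol | COC1(OC)CC[C@@H](O)C=C1C | intermediate
5 | (R)-1-(tert-butyldimethylsilyloxy)-4,4-dimethoxy-3-methylcyclohex-2-ene | COC1(OC)CC[C@@H](O[Si](C)(C)C(C)(C)C)C=C1C | intermediate
6 | (R)-4-(tert-butyldimethylsilyloxy)-2-methylcyclohex-2-en-1-one (C14 carbonyl, C1 methyl, C11 silyloxy) | O=C1CC[C@@H](O[Si](C)(C)C(C)(C)C)C=C1C | intermediate
7 | nerol | CC(C)=CCC/C(C)=C\CO | starting material
8 | neryl 4-methoxybenzyl ether | CC(C)=CCC/C(C)=C\COCc1ccc(OC)cc1 | intermediate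
9 | 6,7-epoxyneryl 4-methoxybenzyl ether (racemic epoxide) | CC1(C)OC1CC/C(C)=C\COCc1ccc(OC)cc1 | intermediate
10 | 6,7-diol from 9 (not isolated) | CC(C)(O)C(O)CC/C(C)=C\COCc1ccc(OC)cc1 | intermediate
11 | (Z)-6-(4-methoxybenzyloxy)-4-methylhex-4-enal (C2 aldehyde, C3–C7 chain) | O=CCC/C(C)=C\COCc1ccc(OC)cc1 | intermediate
12 | lithium enolate of the conjugate adduct; C10 1-methoxyvinyl trans to C11 silyloxy (not isolated) | [Li]OC1=C(C)[C@@H](C(=C)OC)[C@H](O[Si](C)(C)C(C)(C)C)CC1 | intermediate
13 | aldol adduct: C14 ketone, quaternary C1 (methyl and C2 carbinol branch), C10 1-methoxyvinyl trans to the C2 branch and to the C11 silyloxy group; C1, C2, C10 as in the target | O=C1CC[C@@H](O[Si](C)(C)C(C)(C)C)[C@H](C(=C)OC)[C@@]1(C)[C@@H](O)CC/C(C)=C\COCc1ccc(OC)cc1 | intermediate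
14 | C2 triethylsilyl ether of 13 | O=C1CC[C@@H](O[Si](C)(C)C(C)(C)C)[C@H](C(=C)OC)[C@@]1(C)[C@@H](O[Si](CC)(CC)CC)CC/C(C)=C\COCc1ccc(OC)cc1 | intermediate
15 | 2-methoxyoxirane at C9/C8 from 14 (not isolated) | O=C1CC[C@@H](O[Si](C)(C)C(C)(C)C)[C@H](C2(OC)CO2)[C@@]1(C)[C@@H](O[Si](CC)(CC)CC)CC/C(C)=C\COCc1ccc(OC)cc1 | intermediate
16 | C9 dimethyl ketal with C8 primary alcohol (C2 OTES, C11 OTBS, C14 ketone) | O=C1CC[C@@H](O[Si](C)(C)C(C)(C)C)[C@H](C(OC)(OC)CO)[C@@]1(C)[C@@H](O[Si](CC)(CC)CC)CC/C(C)=C\COCc1ccc(OC)cc1 | intermediate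
17 | C2,C8-diol ketone (C11 OTBS) | O=C1CC[C@@H](O[Si](C)(C)C(C)(C)C)[C@H](C(OC)(OC)CO)[C@@]1(C)[C@@H](O)CC/C(C)=C\COCc1ccc(OC)cc1 | intermediate
18 | C2,C8,C14-triol; C14 hydroxyl anti to the C2 hydroxyl, cis to the C2 branch on ring A | O[C@H]1CC[C@@H](O[Si](C)(C)C(C)(C)C)[C@H](C(OC)(OC)CO)[C@@]1(C)[C@@H](O)CC/C(C)=C\COCc1ccc(OC)cc1 | intermediate
19 | C2/C14 acetonide with free C8 alcohol | CC1(C)O[C@H]2CC[C@@H](O[Si](C)(C)C(C)(C)C)[C@H](C(OC)(OC)CO)[C@@]2(C)[C@H](CC/C(C)=C\COCc3ccc(OC)cc3)O1 | intermediate
20 | C8 aldehyde (α,α-dimethoxy aldehyde) | CC1(C)O[C@H]2CC[C@@H](O[Si](C)(C)C(C)(C)C)[C@H](C(OC)(OC)C=O)[C@@]2(C)[C@H](CC/C(C)=C\COCc3ccc(OC)cc3)O1 | intermediate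
21 | β-hydroxy ester (C8 carbinol, C17 methyl, C19 ethyl ester; epimer mixture) | CC1(C)O[C@H]2CC[C@@H](O[Si](C)(C)C(C)(C)C)[C@H](C(OC)(OC)C(O)C(C)C(=O)OCC)[C@@]2(C)[C@H](CC/C(C)=C\COCc3ccc(OC)cc3)O1 | intermediate
22 | β-keto ester (C8 ketone) | CC1(C)O[C@H]2CC[C@@H](O[Si](C)(C)C(C)(C)C)[C@H](C(OC)(OC)C(=O)C(C)C(=O)OCC)[C@@]2(C)[C@H](CC/C(C)=C\COCc3ccc(OC)cc3)O1 | intermediate
23 | chelated lithium enolate of 22 (not isolated) | CC1(C)O[C@H]2CC[C@@H](O[Si](C)(C)C(C)(C)C)[C@H](C(OC)(OC)/C(O[Li])=C(\C)C(=O)OCC)[C@@]2(C)[C@H](CC/C(C)=C\COCc3ccc(OC)cc3)O1 | intermediate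
24 | MOM enol ether ester; O8 cis to the C19 ester, C9 cis to the C17 methyl | CC1(C)O[C@H]2CC[C@@H](O[Si](C)(C)C(C)(C)C)[C@H](C(OC)(OC)/C(OCOC)=C(\C)C(=O)OCC)[C@@]2(C)[C@H](CC/C(C)=C\COCc3ccc(OC)cc3)O1 | intermediate
25 | C11 alcohol | CC1(C)O[C@H]2CC[C@@H](O)[C@H](C(OC)(OC)/C(OCOC)=C(\C)C(=O)OCC)[C@@]2(C)[C@H](CC/C(C)=C\COCc3ccc(OC)cc3)O1 | intermediate
26 | C11 ketone | CC1(C)O[C@H]2CCC(=O)[C@H](C(OC)(OC)/C(OCOC)=C(\C)C(=O)OCC)[C@@]2(C)[C@H](CC/C(C)=C\COCc3ccc(OC)cc3)O1 | intermediate
27 | potassium C11 enolate, C11=C12 (not isolated) | CC1(C)O[C@H]2CC=C(O[K])[C@H](C(OC)(OC)/C(OCOC)=C(\C)C(=O)OCC)[C@@]2(C)[C@H](CC/C(C)=C\COCc3ccc(OC)cc3)O1 | intermediate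
28 | C11 enol triflate | CC1(C)O[C@H]2CC=C(OS(=O)(=O)C(F)(F)F)[C@H](C(OC)(OC)/C(OCOC)=C(\C)C(=O)OCC)[C@@]2(C)[C@H](CC/C(C)=C\COCc3ccc(OC)cc3)O1 | intermediate
29 | C20 allylic alcohol | CC1(C)O[C@H]2CC=C(CO)[C@H](C(OC)(OC)/C(OCOC)=C(\C)C(=O)OCC)[C@@]2(C)[C@H](CC/C(C)=C\COCc3ccc(OC)cc3)O1 | intermediate
30 | C20 tert-butyldiphenylsilyl ether | CC1(C)O[C@H]2CC=C(CO[Si](c3ccccc3)(c3ccccc3)C(C)(C)C)[C@H](C(OC)(OC)/C(OCOC)=C(\C)C(=O)OCC)[C@@]2(C)[C@H](CC/C(C)=C\COCc3ccc(OC)cc3)O1 | intermediate
31 | C7 allylic alcohol | CC1(C)O[C@H]2CC=C(CO[Si](c3ccccc3)(c3ccccc3)C(C)(C)C)[C@H](C(OC)(OC)/C(OCOC)=C(\C)C(=O)OCC)[C@@]2(C)[C@H](CC/C(C)=C\CO)O1 | intermediate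
32 | C7 mesylate (not isolated) | CC1(C)O[C@H]2CC=C(CO[Si](c3ccccc3)(c3ccccc3)C(C)(C)C)[C@H](C(OC)(OC)/C(OCOC)=C(\C)C(=O)OCC)[C@@]2(C)[C@H](CC/C(C)=C\COS(C)(=O)=O)O1 | intermediate
33 | C7 allylic chloride | CC1(C)O[C@H]2CC=C(CO[Si](c3ccccc3)(c3ccccc3)C(C)(C)C)[C@H](C(OC)(OC)/C(OCOC)=C(\C)C(=O)OCC)[C@@]2(C)[C@H](CC/C(C)=C\CCl)O1 | intermediate
34 | chloro alcohol (C19 allylic alcohol, C7 chloride) | CC1(C)O[C@H]2CC=C(CO[Si](c3ccccc3)(c3ccccc3)C(C)(C)C)[C@H](C(OC)(OC)/C(OCOC)=C(\C)CO)[C@@]2(C)[C@H](CC/C(C)=C\CCl)O1 | intermediate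
35 | sodium C19 alkoxide (not isolated) | CC1(C)O[C@H]2CC=C(CO[Si](c3ccccc3)(c3ccccc3)C(C)(C)C)[C@H](C(OC)(OC)/C(OCOC)=C(\C)CO[Na])[C@@]2(C)[C@H](CC/C(C)=C\CCl)O1 | intermediate
36 | thirteen-membered C7–O–C19 bis-allylic ether; O8 cis to C19, C9 trans to C19, C5=C6 Z | CC1(C)O[C@H]2CC=C(CO[Si](c3ccccc3)(c3ccccc3)C(C)(C)C)[C@@H]3C(OC)(OC)/C(OCOC)=C(\C)COC/C=C(/C)CC[C@H](O1)[C@]32C | intermediate
37 | C7-lithiated ether (not isolated) | CC1(C)O[C@H]2CC=C(CO[Si](c3ccccc3)(c3ccccc3)C(C)(C)C)[C@@H]3C(OC)(OC)/C(OCOC)=C(\C)COC([Li])/C=C(/C)CC[C@H](O1)[C@]32C | intermediate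
38 | ten-membered homoallylic alcohol: C7 hydroxyl, C8 MOM ether and isopropenyl; C7, C8 as in the target | CC1(C)O[C@H]2CC=C(CO[Si](c3ccccc3)(c3ccccc3)C(C)(C)C)[C@@H]3C(OC)(OC)[C@@](C(C)=C)(OCOC)[C@@H](O)/C=C(/C)CC[C@H](O1)[C@]32C | intermediate
39 | C19 alkylborane (9-BBN) with C7 borinate (not isolated) | CC1(C)O[C@H]2CC=C(CO[Si](c3ccccc3)(c3ccccc3)C(C)(C)C)[C@@H]3C(OC)(OC)[C@@]([C@@H](C)CB4C5CCCC4CCC5)(OCOC)[C@@H](OB4C5CCCC4CCC5)/C=C(/C)CC[C@H](O1)[C@]32C | intermediate
40 | C7,C19-diol; C17 as in the target | CC1(C)O[C@H]2CC=C(CO[Si](c3ccccc3)(c3ccccc3)C(C)(C)C)[C@@H]3C(OC)(OC)[C@@]([C@@H](C)CO)(OCOC)[C@@H](O)/C=C(/C)CC[C@H](O1)[C@]32C | intermediate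
41 | lactol (not isolated) | CC1(C)O[C@H]2CC=C(CO[Si](c3ccccc3)(c3ccccc3)C(C)(C)C)[C@@H]3C(OC)(OC)[C@@]4(OCOC)[C@H](/C=C(/C)CC[C@H](O1)[C@]32C)OC(O)[C@@H]4C | intermediate
42 | γ-lactone (C8 MOM ether, C9 ketal, acetonide, C20 silyl ether) | CC1(C)O[C@H]2CC=C(CO[Si](c3ccccc3)(c3ccccc3)C(C)(C)C)[C@@H]3C(OC)(OC)[C@@]4(OCOC)[C@H](/C=C(/C)CC[C@H](O1)[C@]32C)OC(=O)[C@@H]4C | intermediate
43 | C2,C14-diol | O[C@H]1CC=C(CO[Si](c2ccccc2)(c2ccccc2)C(C)(C)C)[C@@H]2C(OC)(OC)[C@@]3(OCOC)[C@H](/C=C(/C)CC[C@H](O)[C@]21C)OC(=O)[C@@H]3C | intermediate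
44 | C2,C14-diacetate | CC(=O)O[C@H]1CC=C(CO[Si](c2ccccc2)(c2ccccc2)C(C)(C)C)[C@@H]2C(OC)(OC)[C@@]3(OCOC)[C@H](/C=C(/C)CC[C@H](OC(C)=O)[C@]21C)OC(=O)[C@@H]3C | intermediate
45 | C9 ketone with free C8 hydroxyl and C20 silyl ether | CC(=O)O[C@H]1CC=C(CO[Si](c2ccccc2)(c2ccccc2)C(C)(C)C)[C@@H]2C(=O)[C@@]3(O)[C@H](/C=C(/C)CC[C@H](OC(C)=O)[C@]21C)OC(=O)[C@@H]3C | intermediate
46 | CNP0140109.1 | CC(=O)O[C@H]1CC=C(CO)[C@@H]2C(=O)[C@@]3(O)[C@H](/C=C(/C)CC[C@H](OC(C)=O)[C@]21C)OC(=O)[C@@H]3C | target

**Totals and risks**

Total step count: 34. Longest linear sequence: 31 (steps 1–5 and 9–34).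

1. Step 28 (new method). What may go wrong: lithiation at C19 or C20 instead of C7, followed by [1,2]-shift or silyl migration; reluctance of the electron-rich, fully substituted enol ether carbon to accept the carbanion, so that the [1,2]-shift takes over; attack on the other face of C8. Fallback by known chemistry, setting out from alcohol 31: MnO2 in CH2Cl2 should give the (Z)-enal F1, and SmI2 with MeOH in THF should turn its aldehyde into a ketyl that adds to C8, the β-carbon of the β-alkoxy acrylate (the aldehyde/β-alkoxyacrylate reductive cyclization). This forms C7–C8 and the ten-membered ring; protonation at C17 and lactonization of the C7 alkoxide onto the ethyl ester bring the route back at lactone 42, bypassing steps 25–30.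

2. Step 9. What may go wrong: incomplete transfer of the α-methoxyvinyl group to the α-substituted enone, reversal of the aldol that creates the quaternary carbon, and loss of facial control at C2. Fallback from enone 6: the two C–C bond formations are separated. Cuprate addition in the presence of Me3SiCl should give the silyl enol ether F2, which is isolated. MeLi regenerates lithium enolate 12 free of copper, ZnCl2 converts it to the chlorozinc enolate F3, and this adds to aldehyde 11 under equilibrating conditions to return at aldol adduct 13.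

3. Step 29. What may go wrong: slow hydroboration of the neopentyl-type isopropenyl group, competing attack on a trisubstituted ring alkene, or approach from the other face giving the C17 epimer. Fallback from alcohol 38: kinetic facial control is replaced by thermodynamic control. The C17-epimeric diol F4 is taken through the same TEMPO/PhI(OAc)2 lactonization to the epimeric lactone F5, whose α-centre is equilibrated with DBU in toluene to the more stable epimer with the methyl trans to the C9 branch, returning at lactone 42.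

**Further compounds**

F1 | step 28 | (Z)-enal from 31 (C7 aldehyde, C19 ethyl ester) | CC1(C)O[C@H]2CC=C(CO[Si](c3ccccc3)(c3ccccc3)C(C)(C)C)[C@H](C(OC)(OC)/C(OCOC)=C(\C)C(=O)OCC)[C@@]2(C)[C@H](CC/C(C)=C\C=O)O1
F2 | step 9 | trimethylsilyl enol ether of the conjugate adduct | C[Si](C)(C)OC1=C(C)[C@@H](C(=C)OC)[C@H](O[Si](C)(C)C(C)(C)C)CC1
F3 | step 9 | chlorozinc enolate of the conjugate adduct | Cl[Zn]OC1=C(C)[C@@H](C(=C)OC)[C@H](O[Si](C)(C)C(C)(C)C)CC1
F4 | step 29 | C17 epimer of diol 40 | CC1(C)O[C@H]2CC=C(CO[Si](c3ccccc3)(c3ccccc3)C(C)(C)C)[C@@H]3C(OC)(OC)[C@@]([C@H](C)CO)(OCOC)[C@@H](O)/C=C(/C)CC[C@H](O1)[C@]32C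
F5 | step 29 | C17 epimer of lactone 42 | CC1(C)O[C@H]2CC=C(CO[Si](c3ccccc3)(c3ccccc3)C(C)(C)C)[C@@H]3C(OC)(OC)[C@@]4(OCOC)[C@H](/C=C(/C)CC[C@H](O1)[C@]32C)OC(=O)[C@H]4C
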